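Ring A, a benzoate carbon C1 flanked by oxygenated C2, C3 and C4, then C5–H and methyl-bearing C6, is cut at C1–C6 and C3–C4. One base-mediated operation joins benzyloxy-acetoacetate 1 (C1, C2 and the already oxygenated C3) to crotonate 2 (C4, C5 and C6 with its methyl) by conjugate addition and Dieckmann closure, giving, through acyclic adduct 3, cyclohexanedione 4. Dehydrogenation turns the C2 and C4 carbonyls into phenols, and the benzyl ether keeps O3 distinct so that O4 and then O2 can be alkylated in turn. Rings B and C are added as orsellinaldehyde and benzyl orsellinate by two depside couplings; one hydrogenolysis ends the route.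

Key step: step 1

Remark: the target has no stereocentre; 3 and 4 are carried as mixtures of stereoisomers and tautomers that all converge on 5, and orsellinaldehyde 9 and orsellinic acid 13 are taken as purchasable.

Step 1
Reactants: 1 ethyl 4-(benzyloxy)-3-oxobutanoate; 2 ethyl (E)-but-2-enoate
Product: 4 ethyl 3-(benzyloxy)-6-methyl-2,4-dioxocyclohexane-1-carboxylate (epimer/tautomer mixture), via acyclic Michael adduct 3 (not isolated)
Conditions: NaOEt (1.1 equiv), EtOH, reflux; then aq. HCl, 0 °C
Reagents that add atoms: none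
Why: Ethoxide deprotonates the doubly activated C2 methylene of 1, and this enolate adds to the β-carbon of 2 (Michael addition) to give 3, which creates the C1–C6 bond of ring A. Proton transfer then places an enolate on the benzyloxy-bearing carbon, which attacks the former crotonate ester and expels ethoxide (Dieckmann condensation, 6-exo-trig at the ester carbonyl), creating the C3–C4 bond and closing ring A; the closest known case is the acetoacetate–crotonate route to dihydroorsellinates. The three sp3 centres (C1, C3, C6) are epimerisable, are expected as a mixture under the equilibrating base, and need no control because all are erased on aromatisation. The selectivity needed is regiochemical: the Michael step must use C2 and the closure must use the benzyloxy carbon, and the substrate secures both, since C2 is by far the most acidic site and every other enolisable position could reach an ester only through a four-membered ring. The sequence should be pulled forward by deprotonation of the product to its stabilised β-tricarbonyl enolate, which is why a full equivalent of base is used and the product is released on acidification.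

Step 2
Reactants: 4 ethyl 3-(benzyloxy)-6-methyl-2,4-dioxocyclohexane-1-carboxylate
Product: 5 ethyl 3-(benzyloxy)-2,4-dihydroxy-6-methylbenzoate
Conditions: DDQ (1.2 equiv), 1,4-dioxane, 100 °C
Reagents that add atoms: none
Why: Quinone dehydrogenation of a cyclohexane-1,3-dione to a resorcinol: DDQ should abstract hydride from C6 of the enolised dione and loss of the C5 proton gives the aromatic tautomer, a plain benzyl ether being tolerated and the product lacking any ortho- or para-dihydroxy pair that could be oxidised further.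

Step 3
Reactants: 5 ethyl 3-(benzyloxy)-2,4-dihydroxy-6-methylbenzoate
Product: 6 ethyl 3,4-bis(benzyloxy)-2-hydroxy-6-methylbenzoate
Conditions: BnBr (1.05 equiv), K2CO3 (1.1 equiv), acetone, reflux
Reagents that add atoms: benzyl bromide, BrCc1ccccc1
Why: Williamson ether synthesis in which one equivalent of weak base should alkylate only the more acidic, non-chelated 4-OH (para to the ester), while the 2-OH stays locked in a hydrogen bond to the ester carbonyl.

Step 4
Reactants: 6 ethyl 3,4-bis(benzyloxy)-2-hydroxy-6-methylbenzoate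
Product: 7 ethyl 3,4-bis(benzyloxy)-2-methoxy-6-methylbenzoate
Conditions: MeI (3 equiv), K2CO3 (2 equiv), DMF, 50 °C
Reagents that add atoms: iodomethane, CI
Why: Williamson ether synthesis under more forcing conditions (polar aprotic solvent, excess electrophile, warming) should overcome the hydrogen bond of the salicylate OH, the only acidic site left.

Step 5
Reactants: 7 ethyl 3,4-bis(benzyloxy)-2-methoxy-6-methylbenzoate
Product: 8 3,4-bis(benzyloxy)-2-methoxy-6-methylbenzoic acid
Conditions: KOH (5 equiv), DMSO/H2O, 100 °C; then aq. HCl, 0 °C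
Reagents that add atoms: potassium hydroxide, [K+].[OH-]
Why: Saponification of a doubly ortho-substituted benzoate by poorly solvated hydroxide in hot aqueous DMSO, which leaves aryl benzyl and methyl ethers untouched; cold acidification avoids decarboxylation of the electron-rich acid.

Step 6
Reactants: 8 3,4-bis(benzyloxy)-2-methoxy-6-methylbenzoic acid; 9 2,4-dihydroxy-6-methylbenzaldehyde
Product: 11 4-formyl-3-hydroxy-5-methylphenyl 3,4-bis(benzyloxy)-2-methoxy-6-methylbenzoate, via mixed trifluoroacetic anhydride 10 (not isolated)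
Conditions: (CF3CO)2O, toluene, rt
Reagents that add atoms: none
Why: Depside esterification through a mixed trifluoroacetic anhydride, an acylium-like donor suited to hindered electron-rich benzoic acids, should acylate the free 4-OH of 9, whose 2-OH is hydrogen-bonded to the adjacent aldehyde.

Step 7
Reactants: 11 4-formyl-3-hydroxy-5-methylphenyl 3,4-bis(benzyloxy)-2-methoxy-6-methylbenzoate
Product: 12 4-[[3,4-bis(benzyloxy)-2-methoxy-6-methylbenzoyl]oxy]-2-hydroxy-6-methylbenzoic acid
Conditions: NaClO2, NaH2PO4, 2-methyl-2-butene, t-BuOH/THF/H2O, 0 °C to rt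
Reagents that add atoms: sodium chlorite, [Na+].[O-]Cl=O
Why: Pinnick (Lindgren) oxidation converts the aldehyde to the acid near pH 4 without touching the aryl ester or the benzyl ethers, the alkene trapping hypochlorous acid before it can chlorinate the phenol ring.

Step 8
Reactants: 13 2,4-dihydroxy-6-methylbenzoic acid (orsellinic acid)
Product: 14 benzyl 2,4-dihydroxy-6-methylbenzoate (benzyl orsellinate)
Conditions: BnBr (1.0 equiv), KHCO3 (1.1 equiv), DMF, rt
Reagents that add atoms: benzyl bromide, BrCc1ccccc1
Why: Carboxylate O-alkylation: hydrogencarbonate ionises only the carboxylic acid, so benzyl bromide should give the benzyl ester and leave both phenols free.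

Step 9
Reactants: 12 4-[[3,4-bis(benzyloxy)-2-methoxy-6-methylbenzoyl]oxy]-2-hydroxy-6-methylbenzoic acid; 14 benzyl 2,4-dihydroxy-6-methylbenzoate
Product: 16 benzyl 4-[[4-[[3,4-bis(benzyloxy)-2-methoxy-6-methylbenzoyl]oxy]-2-hydroxy-6-methylbenzoyl]oxy]-2-hydroxy-6-methylbenzoate, via didepside trifluoroacetic mixed anhydride 15 (not isolated)
Conditions: (CF3CO)2O (2 equiv), toluene, 0 °C to rt; then aq. NaHCO3 wash
Reagents that add atoms: none
Why: Depside esterification through a mixed trifluoroacetic anhydride, as in step 6: the activated salicylic-type acyl group of 15 should be taken up by the non-chelated 4-OH of 14, the hydrogen-bonded 2-OH groups of both partners being poor nucleophiles and any transient aryl trifluoroacetate being hydrolysed on work-up.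

Step 10
Reactants: 16 benzyl 4-[[4-[[3,4-bis(benzyloxy)-2-methoxy-6-methylbenzoyl]oxy]-2-hydroxy-6-methylbenzoyl]oxy]-2-hydroxy-6-methylbenzoate
Product: 17 4-[[4-[(3,4-dihydroxy-2-methoxy-6-methylbenzoyl)oxy]-2-hydroxy-6-methylbenzoyl]oxy]-2-hydroxy-6-methylbenzoic acid (CNP0277338.0)
Conditions: H2 (1 atm), 10% Pd/C, EtOAc, rt
Reagents that add atoms: none
Why: Catalytic hydrogenolysis cleaves the two benzyl ethers and the benzyl ester in one neutral operation that does not affect the two aryl (depside) esters or the methyl ether.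

Compound list
1 | ethyl 4-(benzyloxy)-3-oxobutanoate | CCOC(=O)CC(=O)COCc1ccccc1 | starting material
2 | ethyl (E)-but-2-enoate (ethyl crotonate) | C/C=C/C(=O)OCC | starting material
3 | diethyl 2-[(benzyloxy)acetyl]-3-methylpentanedioate (acyclic Michael adduct, diastereomer mixture, not isolated) | CCOC(=O)C(C(=O)COCc1ccccc1)C(C)CC(=O)OCC | intermediate
4 | ethyl 3-(benzyloxy)-6-methyl-2,4-dioxocyclohexane-1-carboxylate (mixture of epimers and enol tautomers) | CCOC(=O)C1C(C)CC(=O)C(OCc2ccccc2)C1=O | intermediate
5 | ethyl 3-(benzyloxy)-2,4-dihydroxy-6-methylbenzoate | CCOC(=O)c1c(C)cc(O)c(OCc2ccccc2)c1O | intermediate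
6 | ethyl 3,4-bis(benzyloxy)-2-hydroxy-6-methylbenzoate | CCOC(=O)c1c(C)cc(OCc2ccccc2)c(OCc2ccccc2)c1O | intermediate
7 | ethyl 3,4-bis(benzyloxy)-2-methoxy-6-methylbenzoate | CCOC(=O)c1c(C)cc(OCc2ccccc2)c(OCc2ccccc2)c1OC | intermediate
8 | 3,4-bis(benzyloxy)-2-methoxy-6-methylbenzoic acid | COc1c(OCc2ccccc2)c(OCc2ccccc2)cc(C)c1C(=O)O | intermediate
9 | 2,4-dihydroxy-6-methylbenzaldehyde (orsellinaldehyde) | Cc1cc(O)cc(O)c1C=O | starting material
10 | 3,4-bis(benzyloxy)-2-methoxy-6-methylbenzoic trifluoroacetic anhydride (not isolated) | COc1c(OCc2ccccc2)c(OCc2ccccc2)cc(C)c1C(=O)OC(=O)C(F)(F)F | intermediate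
11 | 4-formyl-3-hydroxy-5-methylphenyl 3,4-bis(benzyloxy)-2-methoxy-6-methylbenzoate | COc1c(OCc2ccccc2)c(OCc2ccccc2)cc(C)c1C(=O)Oc1cc(C)c(C=O)c(O)c1 | intermediate
12 | 4-[[3,4-bis(benzyloxy)-2-methoxy-6-methylbenzoyl]oxy]-2-hydroxy-6-methylbenzoic acid | COc1c(OCc2ccccc2)c(OCc2ccccc2)cc(C)c1C(=O)Oc1cc(C)c(C(=O)O)c(O)c1 | intermediate
13 | 2,4-dihydroxy-6-methylbenzoic acid (orsellinic acid) | Cc1cc(O)cc(O)c1C(=O)O | starting material
14 | benzyl 2,4-dihydroxy-6-methylbenzoate (benzyl orsellinate) | Cc1cc(O)cc(O)c1C(=O)OCc1ccccc1 | intermediate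
15 | 4-[[3,4-bis(benzyloxy)-2-methoxy-6-methylbenzoyl]oxy]-2-hydroxy-6-methylbenzoic trifluoroacetic anhydride (not isolated) | COc1c(OCc2ccccc2)c(OCc2ccccc2)cc(C)c1C(=O)Oc1cc(C)c(C(=O)OC(=O)C(F)(F)F)c(O)c1 | intermediate
16 | benzyl 4-[[4-[[3,4-bis(benzyloxy)-2-methoxy-6-methylbenzoyl]oxy]-2-hydroxy-6-methylbenzoyl]oxy]-2-hydroxy-6-methylbenzoate | COc1c(OCc2ccccc2)c(OCc2ccccc2)cc(C)c1C(=O)Oc1cc(C)c(C(=O)Oc2cc(C)c(C(=O)OCc3ccccc3)c(O)c2)c(O)c1 | intermediate
17 | 4-[[4-[(3,4-dihydroxy-2-methoxy-6-methylbenzoyl)oxy]-2-hydroxy-6-methylbenzoyl]oxy]-2-hydroxy-6-methylbenzoic acid | COc1c(O)c(O)cc(C)c1C(=O)Oc1cc(C)c(C(=O)Oc2cc(C)c(C(=O)O)c(O)c2)c(O)c1 | target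

Total step count: 10. Longest linear sequence: 9 (steps 1–7, 9 and 10); step 8 is a one-step side branch.

Steps most likely to fail

Step 1. Conjugate addition to the β-methyl-substituted ester may be slow and reversible. Retro-Claisen cleavage or self-condensation of 1 by ethoxide could then outrun ring formation, or the sequence could stall before the Claisen closure. The fallback builds the same ring from the opposite pairing of donor and acceptor. It does not set out from a numbered compound: it replaces 1 and 2 by purchasable 2-(benzyloxy)-N-methoxy-N-methylacetamide, prop-1-enylmagnesium bromide and diethyl malonate, and joins the route again at compound 4. Addition of the Grignard reagent to the Weinreb amide (THF, 0 °C) should give (E)-1-(benzyloxy)pent-3-en-2-one F1; any Z isomer is harmless because the alkene is consumed. NaOEt in EtOH should then add diethyl malonate to this more electrophilic enone to give diethyl 2-[5-(benzyloxy)-4-oxopentan-2-yl]propanedioate F2, which is not isolated. Its benzyloxy-bearing carbanion closes onto a malonate ester, forming C2–C3 in place of C3–C4, and delivers 4 after acidification.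

Step 2. Hydride abstraction from the dione enol may be incomplete, or may compete with oxidation at the benzylic ether CH2 and with degradation of the electron-rich enediol monoether. The fallback sets out from compound 4 and returns at compound 5. Double silylation (Me3SiOTf, Et3N, CH2Cl2, 0 °C) should give ethyl 3-(benzyloxy)-6-methyl-2,4-bis[(trimethylsilyl)oxy]cyclohexa-1,3-diene-1-carboxylate F3. Saegusa–Ito oxidation with Pd(OAc)2 in MeCN (divalent palladium on C1, β-hydride loss from C6, tautomerisation) followed by mild acidic work-up should then give 5.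

Step 9. The mixed anhydride of the salicylic-type acid may acylate the free ortho-hydroxyl of a second molecule of 12, or aroyl transfer to 14 may be slow enough that trifluoroacetylation of the phenols takes over. The fallback removes the free hydroxyl of ring B before the acid is made; it sets out from compound 11 and returns at the target 17. Benzylation of the chelated phenol of 11 (BnBr, K2CO3, DMF, 50 °C) should give 3-(benzyloxy)-4-formyl-5-methylphenyl 3,4-bis(benzyloxy)-2-methoxy-6-methylbenzoate F4. Pinnick oxidation then gives 2-(benzyloxy)-4-[[3,4-bis(benzyloxy)-2-methoxy-6-methylbenzoyl]oxy]-6-methylbenzoic acid F5. This fully protected acid is activated with (CF3CO)2O in toluene as its mixed trifluoroacetic anhydride F6, which is not isolated, and is coupled with 14 to give benzyl 4-[[2-(benzyloxy)-4-[[3,4-bis(benzyloxy)-2-methoxy-6-methylbenzoyl]oxy]-6-methylbenzoyl]oxy]-2-hydroxy-6-methylbenzoate F7. Hydrogenolysis (H2, 10% Pd/C, EtOAc) of its four benzyl groups gives 17.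

Further compounds
F1 | step 1 | (E)-1-(benzyloxy)pent-3-en-2-one | C/C=C/C(=O)COCc1ccccc1
F2 | step 1 | diethyl 2-[5-(benzyloxy)-4-oxopentan-2-yl]propanedioate (not isolated) | CCOC(=O)C(C(=O)OCC)C(C)CC(=O)COCc1ccccc1
F3 | step 2 | ethyl 3-(benzyloxy)-6-methyl-2,4-bis[(trimethylsilyl)oxy]cyclohexa-1,3-diene-1-carboxylate | CCOC(=O)C1=C(O[Si](C)(C)C)C(OCc2ccccc2)=C(O[Si](C)(C)C)CC1C
F4 | step 9 | 3-(benzyloxy)-4-formyl-5-methylphenyl 3,4-bis(benzyloxy)-2-methoxy-6-methylbenzoate | COc1c(OCc2ccccc2)c(OCc2ccccc2)cc(C)c1C(=O)Oc1cc(C)c(C=O)c(OCc2ccccc2)c1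
F5 | step 9 | 2-(benzyloxy)-4-[[3,4-bis(benzyloxy)-2-methoxy-6-methylbenzoyl]oxy]-6-methylbenzoic acid | COc1c(OCc2ccccc2)c(OCc2ccccc2)cc(C)c1C(=O)Oc1cc(C)c(C(=O)O)c(OCc2ccccc2)c1
F6 | step 9 | mixed trifluoroacetic anhydride of acid F5 (not isolated) | COc1c(OCc2ccccc2)c(OCc2ccccc2)cc(C)c1C(=O)Oc1cc(C)c(C(=O)OC(=O)C(F)(F)F)c(OCc2ccccc2)c1
F7 | step 9 | benzyl 4-[[2-(benzyloxy)-4-[[3,4-bis(benzyloxy)-2-methoxy-6-methylbenzoyl]oxy]-6-methylbenzoyl]oxy]-2-hydroxy-6-methylbenzoate | COc1c(OCc2ccccc2)c(OCc2ccccc2)cc(C)c1C(=O)Oc1cc(C)c(C(=O)Oc2cc(C)c(C(=O)OCc3ccccc3)c(O)c2)c(OCc2ccccc2)c1
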